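Cuts: the four O–benzyl bonds go last. Then O1–C2 and C2–C1' are cut (ring B leaves as an aryl Grignard reagent), which leads back to a 3-benzoyloxy-4-arylchroman-2-ol. This lactol is cut at C4–C4a, C3–O and O1–C2 into resorcinol, a ring D cinnamaldehyde and dibenzoyl peroxide.
Enabling feature: C2, C3 and C4 of ring C are C1, Cα and Cβ of an enal that already carries ring D on Cβ. C4a is position 4 of resorcinol and the hydroxyl ortho to it is O1, so β-arylation, α-oxygenation and hemiacetal closure build ring C around C3–C4.
Forward: ring D enal (three steps); one-pot arylation, benzoyloxylation and lactol closure (rings A and D joined, ring C closed); ring B added while the lactol opens in passing; acid re-closure of ring C; hydrogenolysis.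
Stereochemistry: one (S)-diarylprolinol silyl ether blocks the same face in the iminium and in the enamine cycle and sets C4 and C3 (absolute, 3,4-cis). C2 follows from them in the cationic ring closure (2,3-trans).

Key step: step 4

Assumption: flavan numbering (O1, C2, C3, C4, C4a to C8a; ring A fused, ring B on C2, ring D on C4) is used for all chroman intermediates, and the sense of induction of the (S)-catalyst is taken from its usual shielding model (E-iminium ion and E-enamine attacked anti to the CPh2OTMS group).

Step 1
Reactants: 1 2-methoxyresorcinol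
Product: 2 1,3-bis(benzyloxy)-2-methoxybenzene
Conditions: BnBr (2.3 equiv), K2CO3, DMF, 60 °C
Reagents that add atoms: benzyl bromide, BrCc1ccccc1
Why: Williamson ether synthesis on both phenoxides of 1; benzyl is chosen because it should survive POCl3, the amine/peroxide step, the Grignard reagent and mild acid, and all benzyl groups leave together in one final hydrogenolysis.

Step 2
Reactants: 2 1,3-bis(benzyloxy)-2-methoxybenzene
Product: 3 2,4-bis(benzyloxy)-3-methoxybenzaldehyde
Conditions: POCl3, DMF, 0 → 70 °C; then ice-water
Reagents that add atoms: N,N-dimethylformamide, CN(C)C=O; water, O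
Why: Vilsmeier–Haack formylation at C4 of 2, which is para to one benzyloxy group and ortho to the other, whereas C5 is activated only by the flanked, twisted methoxy group, as in the formylation of 1,2,3-trialkoxybenzenes to 2,3,4-trialkoxybenzaldehydes.

Step 3
Reactants: 3 2,4-bis(benzyloxy)-3-methoxybenzaldehyde
Product: 4 (E)-3-[2,4-bis(benzyloxy)-3-methoxyphenyl]prop-2-enal
Conditions: Ph3P=CHCHO (1.2 equiv), toluene, 90 °C
Reagents that add atoms: (triphenylphosphoranylidene)acetaldehyde, O=CC=P(c1ccccc1)(c1ccccc1)c1ccccc1
Why: Wittig reaction with a stabilised formyl ylide, which should give the (E)-enal, while a small excess of ylide and a stop at full conversion limit a second homologation.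

Step 4
Reactants: 4 (E)-3-[2,4-bis(benzyloxy)-3-methoxyphenyl]prop-2-enal; 5 resorcinol; 6 dibenzoyl peroxide
Product: 8 (3S,4R)-4-[2,4-bis(benzyloxy)-3-methoxyphenyl]-2,7-dihydroxychroman-3-yl benzoate (3,4-cis; both lactol anomers), via 4-arylchromane-2,7-diol 7 (not isolated)
Conditions: (S)-2-[diphenyl(trimethylsilyloxy)methyl]pyrrolidine (20 mol %), PhCO2H (20 mol %), 5 (1.3 equiv), THF, 23 °C; then 6 (1.2 equiv), 0 °C
Reagents that add atoms: none
Why: Proposed new method: the amine condenses with 4 to an E-configured, s-trans iminium ion with one face covered by the CPh2OTMS group, so position 4 of 5 attacks the β-carbon from the open face (Friedel–Crafts-type conjugate addition, sets C4) and, after rearomatisation and hydrolysis, the neighbouring hydroxyl adds to the aldehyde in a 6-exo-trig closure that stores the adduct as lactol 7. The aldehyde tautomer of 7 condenses again with the same amine to the E-enamine, which attacks the O–O bond of 6 once more anti to the CPh2OTMS group (sets C3), and a second 6-exo-trig hemiacetalisation gives 8 and withdraws the α-oxy aldehyde from further enamine formation, so that C3 should not epimerise; C2 remains a mobile hemiacetal centre. Since both bonds are made on the same face of the extended C2–C3–C4–ring D chain, O3 and C4a are syn in that zigzag, which becomes the cis relation of O3 and ring D once C4a counts as a member of ring C, and the shielding model assigns the 3β,4β array of the target (3S,4R in 8) to the (S)-catalyst. Closest known reaction types: amine-catalysed Friedel–Crafts alkylation–hemiacetalisation of naphthols and electron-rich phenols with cinnamaldehydes, enamine α-benzoyloxylation of aldehydes with 6, and iminium–enamine cascades that pair an arene nucleophile with an electrophilic halogen source; new are resorcinol as the arene, a peroxide as the cascade electrophile and a lactol as the enamine source. The step needs C- over O-alkylation and position 4 over position 2 of 5 (the oxa-Michael adduct reverts, position 2 is flanked by two hydroxyls, and positions 4 and 6 are equivalent and each keep an ortho hydroxyl for ring closure), monoalkylation (slight excess of 5), and attack of 6 on the enamine rather than on phenol or amine (6 enters cold and only after 4 is consumed, and phenolic additives have been used in such benzoyloxylations).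

Step 5
Reactants: 9 4-bromocatechol
Product: 10 1,2-bis(benzyloxy)-4-bromobenzene
Conditions: BnBr (2.3 equiv), K2CO3, DMF, 60 °C, N2
Reagents that add atoms: benzyl bromide, BrCc1ccccc1
Why: Williamson ether synthesis that masks the catechol with the same group as ring D, so that one final operation frees all phenols.

Step 6
Reactants: 8 (3S,4R)-4-[2,4-bis(benzyloxy)-3-methoxyphenyl]-2,7-dihydroxychroman-3-yl benzoate; 10 1,2-bis(benzyloxy)-4-bromobenzene
Product: 12 (2S,3R)-1-[3,4-bis(benzyloxy)phenyl]-3-[2,4-bis(benzyloxy)-3-methoxyphenyl]-3-(2,4-dihydroxyphenyl)propane-1,2-diol (both C1 epimers), via arylmagnesium bromide 11 (not isolated)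
Conditions: 10 (6.5 equiv), Mg, THF, 40 °C; then 8, THF, −40 → 23 °C; sat. aq NH4Cl
Reagents that add atoms: none
Why: Grignard addition to a lactol: two equivalents of 11 deprotonate the 7-OH and the hemiacetal OH, the magnesium lactolate opens to the phenoxide–aldehyde, which should take up one aryl group faster than it is enolised (C3 and C4 stay as set), two more equivalents remove the benzoate as a triarylmethanol, and the new carbinol centre (flavan C2) needs no control because step 7 ionises it.

Step 7
Reactants: 12 (2S,3R)-1-[3,4-bis(benzyloxy)phenyl]-3-[2,4-bis(benzyloxy)-3-methoxyphenyl]-3-(2,4-dihydroxyphenyl)propane-1,2-diol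
Product: 13 (2R,3S,4R)-2-[3,4-bis(benzyloxy)phenyl]-4-[2,4-bis(benzyloxy)-3-methoxyphenyl]chromane-3,7-diol (2,3-trans-3,4-cis)
Conditions: p-TsOH·H2O (10 mol %), CH2Cl2 (0.01 M), 0 → 23 °C
Reagents that add atoms: none
Why: Acid-induced dehydrative cyclisation of a 1-aryl-3-(2-hydroxyaryl)propane-1,2-diol, the usual ring C closure of flavan-3-ol synthesis: both carbinol epimers ionise to the same 4-benzyloxybenzyl cation, only the ortho hydroxyl of ring A is free to capture it (ring D is fully benzylated), and C2 should be set as 2R (2,3-trans) by a half-chair in which ring D stands quasi-axial to avoid H5, the cis O3 is therefore equatorial and ring B takes the remaining equatorial site, a preference that also holds at equilibrium because the closure is reversible under the acid.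

Step 8
Reactants: 13 (2R,3S,4R)-2-[3,4-bis(benzyloxy)phenyl]-4-[2,4-bis(benzyloxy)-3-methoxyphenyl]chromane-3,7-diol
Product: 14 (2R,3S,4S)-2-(3,4-dihydroxyphenyl)-4-(2,4-dihydroxy-3-methoxyphenyl)chromane-3,7-diol, 4β-(2,4-dihydroxy-3-methoxyphenyl)fisetinidol
Conditions: H2 (1 atm), Pd(OH)2/C, THF–MeOH, 23 °C
Reagents that add atoms: none
Why: Catalytic hydrogenolysis of the four aryl benzyl ethers, the standard last step for benzylated flavan-3-ols; at 1 atm the O1–C2 bond, the methyl ether and the three stereocentres should be left alone (the C4 descriptor changes from R to S only because ring D loses its benzyl groups).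

Compound list
1 | 2-methoxyresorcinol (2-methoxybenzene-1,3-diol) | COc1c(O)cccc1O | starting material
2 | 1,3-bis(benzyloxy)-2-methoxybenzene | COc1c(OCc2ccccc2)cccc1OCc1ccccc1 | intermediate
3 | 2,4-bis(benzyloxy)-3-methoxybenzaldehyde | COc1c(OCc2ccccc2)ccc(C=O)c1OCc1ccccc1 | intermediate
4 | (E)-3-[2,4-bis(benzyloxy)-3-methoxyphenyl]prop-2-enal | COc1c(OCc2ccccc2)ccc(/C=C/C=O)c1OCc1ccccc1 | intermediate
5 | resorcinol | Oc1cccc(O)c1 | starting material
6 | dibenzoyl peroxide | O=C(OOC(=O)c1ccccc1)c1ccccc1 | starting material
7 | (4R)-4-[2,4-bis(benzyloxy)-3-methoxyphenyl]chromane-2,7-diol (lactol anomers, not isolated) | COc1c(OCc2ccccc2)ccc([C@H]2c3ccc(O)cc3OC(O)C2)c1OCc1ccccc1 | intermediate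
8 | (3S,4R)-4-[2,4-bis(benzyloxy)-3-methoxyphenyl]-2,7-dihydroxychroman-3-yl benzoate (3,4-cis, lactol anomers) | COc1c(OCc2ccccc2)ccc([C@H]2c3ccc(O)cc3OC(O)[C@H]2OC(=O)c2ccccc2)c1OCc1ccccc1 | intermediate
9 | 4-bromocatechol (4-bromobenzene-1,2-diol) | Oc1ccc(Br)cc1O | starting material
10 | 1,2-bis(benzyloxy)-4-bromobenzene | Brc1ccc(OCc2ccccc2)c(OCc2ccccc2)c1 | intermediate
11 | 3,4-bis(benzyloxy)phenylmagnesium bromide (not isolated) | Br[Mg]c1ccc(OCc2ccccc2)c(OCc2ccccc2)c1 | intermediate
12 | (2S,3R)-1-[3,4-bis(benzyloxy)phenyl]-3-[2,4-bis(benzyloxy)-3-methoxyphenyl]-3-(2,4-dihydroxyphenyl)propane-1,2-diol (C1 epimers) | COc1c(OCc2ccccc2)ccc([C@@H](c2ccc(O)cc2O)[C@H](O)C(O)c2ccc(OCc3ccccc3)c(OCc3ccccc3)c2)c1OCc1ccccc1 | intermediate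
13 | (2R,3S,4R)-2-[3,4-bis(benzyloxy)phenyl]-4-[2,4-bis(benzyloxy)-3-methoxyphenyl]chromane-3,7-diol | COc1c(OCc2ccccc2)ccc([C@H]2c3ccc(O)cc3O[C@H](c3ccc(OCc4ccccc4)c(OCc4ccccc4)c3)[C@H]2O)c1OCc1ccccc1 | intermediate
14 | (2R,3S,4S)-2-(3,4-dihydroxyphenyl)-4-(2,4-dihydroxy-3-methoxyphenyl)chromane-3,7-diol | COc1c(O)ccc([C@H]2c3ccc(O)cc3O[C@H](c3ccc(O)c(O)c3)[C@H]2O)c1O | target

Total step count: 8. Longest linear sequence: 7 (steps 1, 2, 3, 4, 6, 7, 8).

Steps most likely to fail

Step 4 (bears the label).
- **What may go wrong:** The two alkoxy donors of ring D tame the iminium ion and resorcinol is only a moderate π-nucleophile, so the conjugate addition may be slow. Ring A may be alkylated a second time. The peroxide may oxidise phenols or benzoyloxylate the catalyst nitrogen. Enamine formation from a lactol next to a benzhydryl carbon may be sluggish. The 3,4-cis selectivity may drop if the substrate bias opposes the catalyst.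
- **Fallback (known chemistry; sets out from 4 and 5, returns at 12):** The two catalytic events are separated and the peroxide is given up. 4 and 5 are joined by the amine-catalysed Friedel–Crafts–hemiacetalisation alone and lactol 7 is isolated. D-Proline-catalysed α-aminoxylation with nitrosobenzene (CHCl3, 0 °C), in which the carboxylic acid steers the electrophile, should place oxygen on C3 in the same absolute sense and give the 3-anilinooxy lactol F1. Zn in AcOH–THF cleaves the N–O bond to the chromane-2,3,7-triol F2. F2 with four equivalents of 11, now under chelation by the C3 alkoxide, gives 12.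

Step 7.
- **What may go wrong:** Capture of the C2 cation may show poor facial selectivity. A 1,2-hydride shift from C3 to the cation, or intermolecular C-alkylation of the electron-rich ring A, may compete.
- **Fallback (sets out from 8, returns at 13, also bypasses step 6):** Ring C stays closed and ring B enters by substitution at C2.
  - 8 is acetylated (Ac2O, pyridine, CH2Cl2, 0 °C) to the 2,7-diacetate F3, and TMSBr (CH2Cl2, 0 °C) turns the anomeric acetate into the 2-bromochroman F4.
  - 10 is converted (n-BuLi, toluene–Bu2O, −10 °C; ZnBr2·LiBr) into the arylzinc bromide F5.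
  - F5 replaces the bromide in toluene–Bu2O (23 → 80 °C), in the manner of the uncatalysed arylzinc C-glycosylation of 2-O-acyl glycosyl bromides.
  - The C3 benzoate bridges to C2 on the β face, the face that ring D also covers, so the aryl group should enter from the α face and give the 2,3-trans-2,4-trans flavan diester F6.
  - K2CO3 in MeOH–THF removes benzoate and acetate and gives 13.

Step 6.
- **What may go wrong:** The basic reagent may enolise the α-benzoyloxy aldehyde, with loss of integrity at C3. Benzoyl migration and incomplete ester cleavage may spread the material over several species. The demand for reagent is heavy.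
- **Fallback (sets out from 8 and 10, returns at 12):** A catalytic, weakly basic aryl transfer replaces the Grignard reagent. 10 is converted (n-BuLi, THF, −78 °C; B(OiPr)3; dilute acid) into 3,4-bis(benzyloxy)phenylboronic acid F7. Rhodium-catalysed 1,2-addition of F7 to the aldehyde tautomer of 8 (Rh(acac)(C2H4)2, P(t-Bu)3, DME–H2O, 23 → 50 °C) tolerates the phenols and the ester and should give the carbinol benzoate F8. K2CO3 in MeOH then frees 12.

Further compounds
F1 | step 4 | (3S,4R)-3-(anilinooxy)-4-[2,4-bis(benzyloxy)-3-methoxyphenyl]chromane-2,7-diol (lactol anomers) | COc1c(OCc2ccccc2)ccc([C@H]2c3ccc(O)cc3OC(O)[C@H]2ONc2ccccc2)c1OCc1ccccc1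
F2 | step 4 | (3S,4R)-4-[2,4-bis(benzyloxy)-3-methoxyphenyl]chromane-2,3,7-triol (lactol anomers) | COc1c(OCc2ccccc2)ccc([C@H]2c3ccc(O)cc3OC(O)[C@H]2O)c1OCc1ccccc1
F3 | step 7 | (3S,4R)-2,7-diacetoxy-4-[2,4-bis(benzyloxy)-3-methoxyphenyl]chroman-3-yl benzoate (anomers) | COc1c(OCc2ccccc2)ccc([C@H]2c3ccc(OC(C)=O)cc3OC(OC(C)=O)[C@H]2OC(=O)c2ccccc2)c1OCc1ccccc1
F4 | step 7 | (3S,4R)-7-acetoxy-2-bromo-4-[2,4-bis(benzyloxy)-3-methoxyphenyl]chroman-3-yl benzoate | COc1c(OCc2ccccc2)ccc([C@H]2c3ccc(OC(C)=O)cc3OC(Br)[C@H]2OC(=O)c2ccccc2)c1OCc1ccccc1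
F5 | step 7 | [3,4-bis(benzyloxy)phenyl]zinc bromide | Br[Zn]c1ccc(OCc2ccccc2)c(OCc2ccccc2)c1
F6 | step 7 | (2R,3S,4R)-7-acetoxy-2-[3,4-bis(benzyloxy)phenyl]-4-[2,4-bis(benzyloxy)-3-methoxyphenyl]chroman-3-yl benzoate | COc1c(OCc2ccccc2)ccc([C@H]2c3ccc(OC(C)=O)cc3O[C@H](c3ccc(OCc4ccccc4)c(OCc4ccccc4)c3)[C@H]2OC(=O)c2ccccc2)c1OCc1ccccc1
F7 | step 6 | 3,4-bis(benzyloxy)phenylboronic acid | OB(O)c1ccc(OCc2ccccc2)c(OCc2ccccc2)c1
F8 | step 6 | (2S,3R)-1-[3,4-bis(benzyloxy)phenyl]-3-[2,4-bis(benzyloxy)-3-methoxyphenyl]-3-(2,4-dihydroxyphenyl)-1-hydroxypropan-2-yl benzoate (C1 epimers) | COc1c(OCc2ccccc2)ccc([C@@H](c2ccc(O)cc2O)[C@H](OC(=O)c2ccccc2)C(O)c2ccc(OCc3ccccc3)c(OCc3ccccc3)c2)c1OCc1ccccc1
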